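## Retrosynthetic overview

- **Feature:** each half is numbered as a drimane (ring A = C1–C5 + C10, ring B = C5–C10, linker C11–C11'). Quaternary C10 sits between C5 and the C8=C9 alkene, so with C5 as a carbonyl it is the alpha carbon of a beta,gamma-unsaturated cyclohexenone. Rings B and B' plus the linker can therefore be built as a flat, achiral bis(enone).
- **Endgame:** 25 ⇒ C5–H and C5'–H from tertiary C5 radicals (bis-oxalate 24) ⇒ rings A and A' by double ring-closing metathesis at C2=C3 (21), after reverse prenylation (C4–C5) of diketone 17.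
- **Key disconnection:** 17 ⇒ achiral bis(allyl dienol carbonate) 15 by double decarboxylative asymmetric allylation, which forms C1–C10 and C1'–C10', sets both quaternary centres and leaves the alkenes at C8=C9.
- **Precursor:** 15 ⇒ bis(enone) 12 ⇒ two Stork–Danheiser additions of a C2 alkyne unit to vinylogous ester 4, made from 2-methylcyclohexane-1,3-dione 1.
- **Ring order:** rings B and B' come with 1; rings A and A' close together last, in step 9.

Key step: step 7

Assumption: (S)-t-Bu-PHOX is taken to induce the same spatial sense as with 2-methylcyclohexanone enolates, which maps onto the required 10R,10'R diketone 17 (otherwise the (R)-ligand is used). The C8 centres in 4–12 and the C5 carbinol centres in 20–24 are stereorandom and are erased in steps 6 and 12.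

## Route

Step 1
Reactants: 1 2-methylcyclohexane-1,3-dione
Product: 2 3-isobutoxy-2-methylcyclohex-2-en-1-one
Conditions: i-BuOH, p-TsOH·H2O (cat.), toluene, Dean–Stark, reflux
Reagents that add atoms: isobutanol, CC(C)CO
Why: Acid-catalysed vinylogous esterification with azeotropic removal of water is a standard condensation, and the two carbonyl groups of 1 are equivalent so only one enol ether can form.

Step 2
Reactants: 2 3-isobutoxy-2-methylcyclohex-2-en-1-one
Product: 4 (±)-3-isobutoxy-2,6-dimethylcyclohex-2-en-1-one, via lithium enolate 3 (not isolated)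
Conditions: LiN(i-Pr)2, THF, −78 °C; MeI, −78 → 0 °C
Reagents that add atoms: iodomethane, CI
Why: Stork–Danheiser alkylation, in which LiN(i-Pr)2 deprotonates the vinylogous ester kinetically at its only alpha' position (future C8) and the enolate is C-methylated; the new C8 centre is racemic and harmless because it becomes sp2 in step 6.

Step 3
Reactants: 4 (±)-3-isobutoxy-2,6-dimethylcyclohex-2-en-1-one; 5 ethynyltrimethylsilane
Product: 8 1-ethynyl-3-isobutoxy-2,6-dimethylcyclohex-2-en-1-ol (diastereomer mixture), via lithium (trimethylsilyl)acetylide 6 (not isolated), via silylated lithium alkoxide 7 (not isolated)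
Conditions: 5, n-BuLi, THF, −78 °C; 4, −78 °C → rt; then MeOH, K2CO3 (cat.), rt; H2O work-up, product kept base-washed
Reagents that add atoms: ethynyltrimethylsilane (5), C#C[Si](C)(C)C
Why: 1,2-Addition of a slim lithium acetylide to the vinylogous ester carbonyl (first half of a Stork–Danheiser transposition), followed by base-mediated protodesilylation, keeps the acid-labile tertiary carbinol basic throughout, and the carbinol configuration is irrelevant because that centre is lost in step 4.

Step 4
Reactants: 8 1-ethynyl-3-isobutoxy-2,6-dimethylcyclohex-2-en-1-ol; 4 (±)-3-isobutoxy-2,6-dimethylcyclohex-2-en-1-one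
Product: 11 3,3'-(ethyne-1,2-diyl)bis(2,4-dimethylcyclohex-2-en-1-one) (C4/C4' stereorandom), via dilithiated carbinol 9 (not isolated), via ynediol 10 (not isolated)
Conditions: n-BuLi (2.05 equiv), THF, −78 → 0 °C; 4, −78 °C → rt; then 2 M aq HCl, THF, rt
Reagents that add atoms: water, O
Why: The alkoxide–acetylide dianion adds to a second molecule of 4 as in step 3, and aqueous acid then ionises both enol-ether-assisted tertiary carbinols and hydrolyses the oxocarbenium ions (double Stork–Danheiser transposition), which places the carbonyls at C5 and C5' and the linker carbons on C9 and C9'.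

Step 5
Reactants: 11 3,3'-(ethyne-1,2-diyl)bis(2,4-dimethylcyclohex-2-en-1-one)
Product: 12 3,3'-(ethane-1,2-diyl)bis(2,4-dimethylcyclohex-2-en-1-one) (C4/C4' stereorandom)
Conditions: H2 (1 atm), 10% Pd/C, EtOAc, rt, stopped after 2 equiv H2
Reagents that add atoms: none
Why: Heterogeneous catalytic hydrogenation saturates the accessible alkyne, whereas the two tetrasubstituted enone alkenes are reduced far more slowly, so stopping at two equivalents of H2 should leave them intact.

Step 6
Reactants: 12 3,3'-(ethane-1,2-diyl)bis(2,4-dimethylcyclohex-2-en-1-one); 13 allyl chloroformate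
Product: 15 1,2-bis[5-(allyloxycarbonyloxy)-2,6-dimethylcyclohexa-1,5-dien-1-yl]ethane (achiral bis(allyl dienol carbonate)), via dipotassium bis(dienolate) 14 (not isolated)
Conditions: KOt-Bu (2.4 equiv), THF, 0 °C → rt, 1 h; then 13 (3 equiv), −78 → 0 °C
Reagents that add atoms: allyl chloroformate (13), C=CCOC(=O)Cl
Why: Reversible deprotonation by KOt-Bu funnels each enone to the most stable linearly conjugated endocyclic dienolate (C5=C10–C9=C8, tetrasubstituted alkene, the regiochemistry that underlies classical deconjugative alkylation of 3-alkylcyclohexenones) rather than the cross-conjugated C6 or exocyclic C11 enolate, and the hard chloroformate acylates the potassium enolate on oxygen (enol carbonate formation), while any C10-acylated beta-keto ester would ionise to the same palladium dienolate in step 7.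

Step 7
Reactants: 15 1,2-bis[5-(allyloxycarbonyloxy)-2,6-dimethylcyclohexa-1,5-dien-1-yl]ethane
Product: 17 (2R,2'R)-3,3'-(ethane-1,2-diyl)bis(2-allyl-2,4-dimethylcyclohex-3-en-1-one) (drimane 10R,10'R), via mono-allylated carbonate 16 (not isolated)
Conditions: Pd2(dba)3 (5 mol %), (S)-t-Bu-PHOX [(S)-4-tert-butyl-2-(2-diphenylphosphinophenyl)-4,5-dihydrooxazole] (12.5 mol %), THF, 25 °C; meso isomer removed by chromatography or crystallisation; product kept below 40 °C
Reagents that add atoms: none
Why: Zerovalent palladium bound to the phosphinooxazoline ionises each allyl carbonate, CO2 departs, and the O-bound allylpalladium dienolate forges C1–C10 (then C1'–C10' via 16) by inner-sphere reductive elimination through a seven-membered cyclic transition state. The closest known reaction type is the decarboxylative asymmetric allylic alkylation (Tsuji–Trost type) of tetrasubstituted cyclic allyl enol carbonates, which has also been run twice on one molecule, and alpha attack on an extended enolate is the classical outcome of deconjugative alkylation. No ring is closed. C10 and C10' are set by the catalyst alone, the tert-butyl oxazoline and PPh2 quadrants exposing one enolate face, and the (S)-ligand that gives (S)-2-allyl-2-methylcyclohexanone corresponds spatially to the 10R,10'R product needed here (the descriptor changes only because C9 outranks the allyl carbon). The step needs alpha (C10) over gamma (C8) allylation and no enolate scrambling, which the substrate secures because the carbonate oxygen on C5 holds palladium three atoms from C10 and out of reach of C8, C10 carries the largest dienolate coefficient, and the enolate is released site-specifically without a proton source, so the alkene is left at C8=C9. Because two catalyst-controlled events occur in one molecule, most wrong-face events should end in the separable meso diastereomer and the C2-symmetric 17 should be enriched beyond the single-event selectivity (Horeau-type amplification).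

Step 8
Reactants: 17 (2R,2'R)-3,3'-(ethane-1,2-diyl)bis(2-allyl-2,4-dimethylcyclohex-3-en-1-one); 18 prenyl bromide
Product: 20 (2R,2'R)-3,3'-(ethane-1,2-diyl)bis[2-allyl-2,4-dimethyl-1-(2-methylbut-3-en-2-yl)cyclohex-3-en-1-ol] (carbinol epimers at drimane C5/C5'), via prenylzinc bromide 19 (not isolated)
Conditions: 18 (5 equiv), Zn dust, LiCl, THF, 0 °C; then 17, −20 → 0 °C; H2O quench
Reagents that add atoms: prenyl bromide (18), CC(C)=CCBr
Why: Barbier-type allylzinc addition through a closed six-membered SE2' (Zimmerman–Traxler) transition state delivers the tertiary terminus (C4) to the C5 carbonyl; the non-basic reagent avoids C6 enolisation, the low temperature suppresses retro-allylation to the linear isomer, and the new C5 carbinol centres may form as a mixture because they are erased in step 12.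

Step 9
Reactants: 20 (2R,2'R)-3,3'-(ethane-1,2-diyl)bis[2-allyl-2,4-dimethyl-1-(2-methylbut-3-en-2-yl)cyclohex-3-en-1-ol]
Product: 21 1,2-bis[(8aR)-4a-hydroxy-2,5,5,8a-tetramethyl-3,4,4a,5,8,8a-hexahydronaphthalen-1-yl]ethane (4a epimers)
Conditions: second-generation Grubbs catalyst RuCl2(=CHPh)(PCy3)(SIMes) (2 × 5 mol %), CH2Cl2 (high dilution), 40 °C
Reagents that add atoms: none
Why: Double ring-closing metathesis initiates at each unhindered allyl terminus and closes the six-membered ring A onto the neighbouring neopentyl vinyl group (C2=C3), helped by the gem-dialkyl effect; both C5 epimers can cyclise to cis- or trans-fused rings, and the tetrasubstituted C8=C9 alkenes are inert.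

Step 10
Reactants: 21 1,2-bis[(8aR)-4a-hydroxy-2,5,5,8a-tetramethyl-3,4,4a,5,8,8a-hexahydronaphthalen-1-yl]ethane
Product: 22 1,2-bis[(8aR)-4a-hydroxy-2,5,5,8a-tetramethyl-3,4,4a,5,6,7,8,8a-octahydronaphthalen-1-yl]ethane (4a epimers)
Conditions: H2 (1 atm), 10% Pd/C, EtOAc, rt
Reagents that add atoms: none
Why: Catalytic hydrogenation discriminates by substitution, so the cis-disubstituted C2=C3 alkenes are saturated while the tetrasubstituted C8=C9 alkenes next to quaternary C10 stay untouched.

Step 11
Reactants: 22 1,2-bis[(8aR)-4a-hydroxy-2,5,5,8a-tetramethyl-3,4,4a,5,6,7,8,8a-octahydronaphthalen-1-yl]ethane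
Product: 24 bis(methyl oxalate) of 22 (4a-O-C(O)CO2Me on both halves), via dilithium dialkoxide 23 (not isolated)
Conditions: n-BuLi (2.2 equiv), THF, −78 °C; ClC(O)CO2Me (3 equiv), −78 °C → rt
Reagents that add atoms: methyl chlorooxoacetate, COC(=O)C(=O)Cl
Why: O-Acylation of the preformed lithium alkoxide with the very electrophilic, sterically small oxalyl monoester chloride is the standard way to activate a congested tertiary alcohol for radical deoxygenation, and the lithium counter-ion at low temperature disfavours anionic fragmentation of the C5–C10 bond.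

Step 12
Reactants: 24 bis(methyl oxalate) of 22
Product: 25 1,2-bis[(4aS,8aS)-2,5,5,8a-tetramethyl-3,4,4a,5,6,7,8,8a-octahydronaphthalen-1-yl]ethane (target CNP0372467.1)
Conditions: Bu3SnH (6 equiv, 0.3 M), AIBN (cat.), toluene, 110 °C
Reagents that add atoms: none
Why: Barton–McCombie-type deoxygenation of a tertiary methyl oxalate releases the planar C5 radical from either epimer; Bu3SnH should deliver hydrogen to the alpha face, anti to the axial C10 methyl and the 4-beta methyl, to give the trans ring fusion (5S,5'S), and the high stannane concentration outruns any homoallyl to cyclopropylcarbinyl rearrangement through C9.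

## Compound list

1 | 2-methylcyclohexane-1,3-dione | CC1C(=O)CCCC1=O | starting material
2 | 3-isobutoxy-2-methylcyclohex-2-en-1-one | CC1=C(OCC(C)C)CCCC1=O | intermediate
3 | lithium enolate of 2 (not isolated) | CC1=C(OCC(C)C)CCC=C1O[Li] | intermediate
4 | (±)-3-isobutoxy-2,6-dimethylcyclohex-2-en-1-one | CC1CCC(OCC(C)C)=C(C)C1=O | intermediate
5 | ethynyltrimethylsilane | C#C[Si](C)(C)C | starting material
6 | lithium (trimethylsilyl)acetylide (not isolated) | [Li]C#C[Si](C)(C)C | intermediate
7 | lithium 3-isobutoxy-2,6-dimethyl-1-[(trimethylsilyl)ethynyl]cyclohex-2-en-1-olate (not isolated) | CC1CCC(OCC(C)C)=C(C)C1(O[Li])C#C[Si](C)(C)C | intermediate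
8 | 1-ethynyl-3-isobutoxy-2,6-dimethylcyclohex-2-en-1-ol (diastereomer mixture) | CC1CCC(OCC(C)C)=C(C)C1(O)C#C | intermediate
9 | dilithiated carbinol, O,C-dilithio 8 (not isolated) | CC1CCC(OCC(C)C)=C(C)C1(O[Li])C#C[Li] | intermediate
10 | 1,1'-(ethyne-1,2-diyl)bis(3-isobutoxy-2,6-dimethylcyclohex-2-en-1-ol) (not isolated) | CC1CCC(OCC(C)C)=C(C)C1(O)C#CC1(O)C(C)CCC(OCC(C)C)=C1C | intermediate
11 | 3,3'-(ethyne-1,2-diyl)bis(2,4-dimethylcyclohex-2-en-1-one) (C4/C4' stereorandom) | CC1CCC(=O)C(C)=C1C#CC1=C(C)C(=O)CCC1C | intermediate
12 | 3,3'-(ethane-1,2-diyl)bis(2,4-dimethylcyclohex-2-en-1-one) (C4/C4' stereorandom) | CC1CCC(=O)C(C)=C1CCC1=C(C)C(=O)CCC1C | intermediate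
13 | allyl chloroformate | C=CCOC(=O)Cl | starting material
14 | dipotassium bis(dienolate) of 12 (not isolated) | [K]OC1=C(C)C(CCC2=C(C)CCC(O[K])=C2C)=C(C)CC1 | intermediate
15 | 1,2-bis[5-(allyloxycarbonyloxy)-2,6-dimethylcyclohexa-1,5-dien-1-yl]ethane (achiral) | C(CC1=C(C)CCC(OC(=O)OCC=C)=C1C)C1=C(C)CCC(OC(=O)OCC=C)=C1C | intermediate
16 | mono-allylated carbonate, one half (R)-ketone and one half dienol carbonate (not isolated) | C=CCOC(=O)OC1=C(C)C(CCC2=C(C)CCC(=O)[C@]2(C)CC=C)=C(C)CC1 | intermediate
17 | (2R,2'R)-3,3'-(ethane-1,2-diyl)bis(2-allyl-2,4-dimethylcyclohex-3-en-1-one) | C(CC1=C(C)CCC(=O)[C@]1(C)CC=C)C1=C(C)CCC(=O)[C@]1(C)CC=C | intermediate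
18 | prenyl bromide (1-bromo-3-methylbut-2-ene) | CC(C)=CCBr | starting material
19 | prenylzinc bromide (not isolated) | CC(C)=CC[Zn]Br | intermediate
20 | (2R,2'R)-3,3'-(ethane-1,2-diyl)bis[2-allyl-2,4-dimethyl-1-(2-methylbut-3-en-2-yl)cyclohex-3-en-1-ol] (carbinol epimers) | C(CC1=C(C)CCC(O)(C(C)(C)C=C)[C@]1(C)CC=C)C1=C(C)CCC(O)(C(C)(C)C=C)[C@]1(C)CC=C | intermediate
21 | 1,2-bis[(8aR)-4a-hydroxy-2,5,5,8a-tetramethyl-3,4,4a,5,8,8a-hexahydronaphthalen-1-yl]ethane (4a epimers) | C(CC1=C(C)CCC2(O)C(C)(C)C=CC[C@]12C)C1=C(C)CCC2(O)C(C)(C)C=CC[C@]12C | intermediate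
22 | 1,2-bis[(8aR)-4a-hydroxy-2,5,5,8a-tetramethyl-3,4,4a,5,6,7,8,8a-octahydronaphthalen-1-yl]ethane (4a epimers) | C(CC1=C(C)CCC2(O)C(C)(C)CCC[C@]12C)C1=C(C)CCC2(O)C(C)(C)CCC[C@]12C | intermediate
23 | dilithium dialkoxide of 22 (not isolated) | C(CC1=C(C)CCC2(O[Li])C(C)(C)CCC[C@]12C)C1=C(C)CCC2(O[Li])C(C)(C)CCC[C@]12C | intermediate
24 | bis(methyl oxalate) of 22 (4a epimers) | C(CC1=C(C)CCC2(OC(=O)C(=O)OC)C(C)(C)CCC[C@]12C)C1=C(C)CCC2(OC(=O)C(=O)OC)C(C)(C)CCC[C@]12C | intermediate
25 | 1,2-bis[(4aS,8aS)-2,5,5,8a-tetramethyl-3,4,4a,5,6,7,8,8a-octahydronaphthalen-1-yl]ethane | CC1=C(CCC2=C(C)CC[C@H]3C(C)(C)CCC[C@]23C)[C@@]2(C)CCCC(C)(C)[C@@H]2CC1 | target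

## Step count

Total step count: 12. Longest linear sequence: 12 steps, from 1 to 25.

## Three steps most likely to fail

**Step 7.**
- What may go wrong: facial selectivity may erode at the crowded, fully substituted dienolate, which inflates the meso fraction. Some material may also leak into gamma allylation at C8 or into protonation back to the enone.
- Fallback: it sets out from 12 and gives up catalytic stereocontrol. Classical deconjugative alpha-allylation (KOt-Bu, allyl bromide, t-BuOH/THF, 0 °C) should give the stereorandom 3,3'-(ethane-1,2-diyl)bis(2-allyl-2,4-dimethylcyclohex-3-en-1-one) F1. The meso form is removed by chromatography or crystallisation. The C2-symmetric racemate is then resolved by preparative chromatography on a chiral stationary phase.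
- Return: the (R,R)-enantiomer is 17, where the route is rejoined.

**Step 8.**
- What may go wrong: congestion between C4, C5 and C10 may block the addition. Reversible addition followed by retro-allylation may also drain the kinetic tertiary-terminus adduct into the linear prenyl isomer.
- Fallback: it sets out from 17 and makes the C4–C5 bond intramolecularly.
  - Chemoselective hydroboration of the two terminal alkenes with 9-BBN-H (THF, rt, hindered ketones left alone) gives the bis(B-alkyl-9-borabicyclononane) F2.
  - F2 is coupled without isolation with 2-bromopropene (B-alkyl Suzuki–Miyaura, PdCl2(dppf), K3PO4, DMF/THF/H2O) to give (2R,2'R)-3,3'-(ethane-1,2-diyl)bis[2,4-dimethyl-2-(4-methylpent-4-en-1-yl)cyclohex-3-en-1-one] F3.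
  - Metal-hydride hydrogen-atom-transfer reductive alkene–ketone cyclisation (Fe(acac)3, PhSiH3 in excess, EtOH, 60 °C) turns each 1,1-disubstituted alkene into the tertiary C4 radical, which closes onto C5 in 6-exo mode. The excess silane is there to reduce the alkoxy radical before it can undergo beta-scission.
- Return: the route is rejoined directly at 22, replacing steps 8 to 10.

**Step 11.**
- What may go wrong: acylation of the tertiary alkoxide flanked by two quaternary carbons may be incomplete, or the oxalate may be lost by premature elimination.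
- Fallback: it sets out from 22. Dehydration with SOCl2/pyridine (0 °C) can only run toward C6, since C4 and C10 carry no hydrogen. It gives 1,2-bis[(8aR)-2,5,5,8a-tetramethyl-3,5,6,7,8,8a-hexahydronaphthalen-1-yl]ethane F4. Mukaiyama-type hydrogen-atom-transfer hydrogenation (Mn(dpm)3, PhSiH3, t-BuOOH, i-PrOH, rt) of the trisubstituted C5=C6 alkenes, which react faster than the shielded tetrasubstituted C8=C9 alkenes, passes through the same C5 radical and should give the trans fusion.
- Return: the route is rejoined at 25.

## Further compounds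

F1 | step 7 | 3,3'-(ethane-1,2-diyl)bis(2-allyl-2,4-dimethylcyclohex-3-en-1-one), racemic plus meso forms | C(CC1=C(C)CCC(=O)C1(C)CC=C)C1=C(C)CCC(=O)C1(C)CC=C
F2 | step 8 | (2R,2'R)-3,3'-(ethane-1,2-diyl)bis{2-[3-(9-borabicyclo[3.3.1]nonan-9-yl)propyl]-2,4-dimethylcyclohex-3-en-1-one} | C(CC1=C(C)CCC(=O)[C@]1(C)CCCB1C2CCCC1CCC2)C1=C(C)CCC(=O)[C@]1(C)CCCB1C2CCCC1CCC2
F3 | step 8 | (2R,2'R)-3,3'-(ethane-1,2-diyl)bis[2,4-dimethyl-2-(4-methylpent-4-en-1-yl)cyclohex-3-en-1-one] | C(CC1=C(C)CCC(=O)[C@]1(C)CCCC(C)=C)C1=C(C)CCC(=O)[C@]1(C)CCCC(C)=C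
F4 | step 11 | 1,2-bis[(8aR)-2,5,5,8a-tetramethyl-3,5,6,7,8,8a-hexahydronaphthalen-1-yl]ethane | C(CC1=C(C)CC=C2C(C)(C)CCC[C@]12C)C1=C(C)CC=C2C(C)(C)CCC[C@]12C
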